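Raising the charge of solid substrate by a factor of 17.6, from the beta run to the delta run, raised the ring per litre at 30 h by a factor of 3.52.

| flask | solid substrate | remark | time |
|---|---|---|---|
| beta | 0.029 M | run made earlier |  |
| delta | 0.51 M | run made earlier |  |
| south-west | 0.80 M |  | 30 h |
| east | 0.12 M |  | 30 h |
| west | 0.10 M |  | 30 h |
| south | 0.050 M |  | 30 h |
| north | 0.20 M |  | 30 h |

| beta: time / h | beta: ring / % | delta: time / h | delta: ring / % |
|---|---|---|---|
| 2.50 | 5.2 | 6.00 | 3.0 |
| 8.00 | 23.8 | 12.0 | 3.7 |
| 15.0 | 42.3 | 20.0 | 6.7 |
| 20.0 | 48.8 | 25.0 | 9.2 |
| 30.0 | 62.5 | 30.0 | 12.5 |

(scatter of a reading: 1 percentage point)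

- solid, in amounts per volume of the solution: solid substrate
- at the start none of the solid substrate is in solution
- what has only dissolved of solid substrate counts as not reacted

* the flasks put in order of amount of ring, in percent of the solid substrate charged, best first, at 30 h (south-west / east / west / south / north)
* the amount of ring, in percent of the solid substrate charged of the flask you put first, at 30 h
* the amount of ring, in percent of the solid substrate charged of the flask you put last, at 30 h

That ratio suggests reckoning with two amounts, the ring made per litre and the charge. Suppose undissolved solid holds the solution at a steady level. Ring then forms at a constant rate, a zero-order stretch, whose integral is rate times time, so the ring per litre is the same for any charge that keeps solid to the end. The delta run reads 12.5% of 0.51 M, so the ring per litre made by 30 h is 0.0638 M, a single reading with its scatter; call this the ring over solid.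

percent of ring = ring over solid / charge

south-west: 0.0638 M / 0.80 M = 7.97%

The beta run reads 62.5%, which I take as the percent of a charge that dissolves early. The two rules meet at a charge of 0.102 M, and south, at 0.050 M, and west, at 0.10 M, are both less than that. My reckoning therefore gives south and west the same 62.5%, a tie, and above that charge the percent falls as the charge rises: east 53.1%, north 31.9%, south-west 7.97%.

The forecast, from “a saturated solution over excess solid”, gives south > west > east > north > south-west, with 62% and 7.6%; it ranks south above west, where my reckoning ties them, and its low is under my 7.97%.

The simulation gives south > west > east > north > south-west, with south at 56.6% and south-west at 8.38%.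

    starting material → ring (k = 0.0441 h⁻¹)
    2 starting material → open dimer (k = 0.360 L mol⁻¹ h⁻¹)
    starting material + open dimer → open trimer (k = 0.0650 L mol⁻¹ h⁻¹)
    solid substrate ⇌ starting material, rate k4*(cs4 - [starting material]) while solid is left; crystals form when [starting material] > cs4 (solubility = 0.130 M, k = 0.0797 h⁻¹)

South stands 5.9 percentage points below the beta reading. South-west, with 76.3% of its charge still solid at 30.0 h, holds 0.0670 M of ring per litre, against the ring over solid of 0.0638 M. The neighbouring flask is south-west charged with 2.0 M, and 90.5% of its charge is still solid at 30.0 h. The ring over solid gives it 0.0638 M / 2.0 M = 3.19%, and the flask gives 3.35%.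

(The readings are simulated with constants of no real substance; the scatter is artificial.)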